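**Retrosynthetic overview**

1. The 21-membered ring is opened at the diene (Stille coupling of a vinylstannane on fragment A with a 2-iodoalkene on fragment B) and at the ester (an acylketene released from a dioxinone is captured by the lactone C4 hydroxyl). The 3(2H)-furanone is the cyclodehydration product of the α′-hydroxy β,δ-diketo ester formed in that capture.
2. Fragment B: geraniol gives the tertiary carbinol (asymmetric epoxidation, epoxy chloride fragmentation to the propargylic alcohol, hydrozirconation–iodination). Two boron anti-aldols (lactate-derived ketone, then (R)-glyceraldehyde acetonide) and a 1,3-anti reduction set the six contiguous centres.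
3. Fragment A: the δ-lactone (O1, C2 carbonyl, C3 methyl, C4 oxygen, C5, C6 quaternary) is closed at C2–C3 by a three-component Prins cyclization of a tertiary (Z)-homoallylic, propargylic alcohol with trimethyl orthoformate and trifluoroacetic acid. The lactol ether is then oxidized to the lactone.
4. Enabling feature: the lactone is a 4-oxygenated tetrahydropyran in which O1 and the C4 oxygen stand 1,3 across C2–C3 and the C3 methyl is cis to the C4 oxygen. This is the retron of a Prins closure of a (Z)-alkene, one oxidation level below the lactone at C2. The quaternary C6 can carry an ethynyl group, slim enough to sit axial and later the handle for the diene.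
5. Ring order: tetrahydropyran/lactone (steps 7–8), furanone (step 31), macrocycle (step 32).

Key step: step 7

Remark: the anomeric carbon of 14 and the carbinol carbons of 29 and 46 are carried as mixtures because each is later oxidized or cleaved; lactone locants follow tetrahydropyran-2-one numbering.

**Fragment A**

Step 1
Reactants: 1 (S)-2-hydroxybutanoic acid; 2 pivalaldehyde
Product: 3 (2S,5S)-2-tert-butyl-5-ethyl-1,3-dioxolan-4-one
Conditions: p-TsOH·H2O (cat.), H2SO4 (cat.), pentane, reflux, Dean–Stark; cis isomer purified by crystallization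
Reagents that add atoms: none
Why: Acid-catalysed acetalization gives the cis-dioxolanone as the favoured isomer and stores the configuration of 1 at the acetal carbon (Seebach self-regeneration of stereocentres).

Step 2
Reactants: 3 dioxolanone; 4 1-bromobut-2-yne
Product: 6 (2S,5R)-5-(but-2-yn-1-yl)-2-tert-butyl-5-ethyl-1,3-dioxolan-4-one, via lithium enolate 5 (not isolated)
Conditions: LiN(i-Pr)2, THF, −78 °C; then 4, −78 → −20 °C
Reagents that add atoms: none
Why: Seebach alkylation: the planar enolate is attacked by the propargylic bromide anti to the tert-butyl group, which sets the fully substituted carbinol carbon (later lactone C6) with overall retention.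

Step 3
Reactants: 6 alkynyl dioxolanone
Product: 7 (2S,5R)-5-[(Z)-but-2-en-1-yl]-2-tert-butyl-5-ethyl-1,3-dioxolan-4-one
Conditions: H2 (1 atm), Pd/CaCO3 poisoned with Pb(OAc)2 (Lindlar catalyst), quinoline, EtOAc, rt
Reagents that add atoms: none
Why: Lindlar semi-hydrogenation adds hydrogen syn to the only alkyne and should give the (Z)-alkene that step 7 needs for an axial methyl group.

Step 4
Reactants: 7 (Z)-butenyl dioxolanone
Product: 8 (R,Z)-2-ethylhex-4-ene-1,2-diol
Conditions: LiAlH4, Et2O, 0 °C → rt; Fieser work-up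
Reagents that add atoms: none
Why: Hydride reduction of the lactone carbonyl opens the auxiliary ring and releases the tertiary/primary diol without touching the stereocentre.

Step 5
Reactants: 8 diol
Product: 9 (R,Z)-2-ethyl-2-hydroxyhex-4-enal
Conditions: SO3·pyridine, DMSO, i-Pr2NEt, CH2Cl2, 0 °C
Reagents that add atoms: none
Why: Parikh–Doering oxidation converts only the primary alcohol, the tertiary one being inert.

Step 6
Reactants: 9 hydroxy aldehyde
Product: 10 (R,Z)-3-ethylhept-5-en-1-yn-3-ol
Conditions: dimethyl (1-diazo-2-oxopropyl)phosphonate, K2CO3, MeOH, 0 °C → rt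
Reagents that add atoms: dimethyl (1-diazo-2-oxopropyl)phosphonate (COP(=O)(OC)C(=[N+]=[N-])C(C)=O)
Why: Seyferth–Gilbert homologation in the Ohira–Bestmann variant turns the aldehyde into the terminal alkyne under mild carbonate conditions; the α-carbon carries no hydrogen and cannot epimerize.

Step 7
Reactants: 10 (R,Z)-3-ethylhept-5-en-1-yn-3-ol; 11 trimethyl orthoformate
Product: 14 (3S,4S,6R)-6-ethyl-6-ethynyl-2-methoxy-3-methyltetrahydro-2H-pyran-4-ol (anomers), via mixed orthoformate 12 (not isolated), via trifluoroacetate 13 (not isolated)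
Conditions: HC(OMe)3 (3 equiv), CF3CO2H (15 equiv), CH2Cl2, −20 → 0 °C; then MeOH, K2CO3, 0 °C → rt
Reagents that add atoms: trifluoroacetic acid (OC(=O)C(F)(F)F)
Why: Proposed new method: acid exchanges the tertiary alcohol into orthoformate 12, loss of methanol gives a dialkoxycarbenium ion on O1 whose carbon (C2) is attacked by the (Z)-alkene carbon C3, and the C4 cation is captured by trifluoroacetate, so that alcohol, one-carbon unit and oxygen nucleophile are joined in one operation. The closest known reaction type is the Prins cyclization of homoallylic alcohols with aldehydes or acetals in trifluoroacetic acid; the extension is the orthoformate-level electrophile, which is known to add to π-nucleophiles of similar strength (allylsilanes, enol ethers) and which, being doubly oxygen-stabilized, should gain nothing from the 2-oxonia-Cope path that erodes Prins reactions of tertiary alcohols. The tetrahydropyran is closed by C2–C3 bond formation in a 6-endo-trig mode through a chair. C3 is set by the Z geometry of the alkene (methyl axial) and C4 by equatorial capture of the tetrahydropyranyl cation (hence 3,4-cis); both are set relative to C6 by the chair in which ethyl is equatorial and the slim ethynyl group (A value about 0.4 against about 1.8 for ethyl) is axial. The anomeric centre is formed as a mixture and is removed in step 8. The step needs selection between the two chairs that differ in the axial group on C6, which the ethynyl group should secure, and it needs the tertiary C–O bond to stay intact, which the poorly stabilized propargylic cation should secure.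

Step 8
Reactants: 14 lactol methyl ether
Product: 15 (3S,4S,6R)-6-ethyl-6-ethynyl-4-hydroxy-3-methyltetrahydro-2H-pyran-2-one
Conditions: mCPBA, BF3·OEt2, CH2Cl2, 0 °C → rt
Reagents that add atoms: 3-chloroperbenzoic acid (OOC(=O)c1cccc(Cl)c1)
Why: Grieco oxidation: BF3 ionizes the acetal to the cyclic oxocarbenium ion, the peracid adds and the peroxy acetal fragments to the lactone; the alkyne and the secondary alcohol should be inert to the peracid under these conditions.

Step 9
Reactants: 15 alkynyl lactone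
Product: 16 (3S,4S,6R)-6-ethyl-4-hydroxy-3-methyl-6-[(E)-2-(tributylstannyl)vinyl]tetrahydro-2H-pyran-2-one
Conditions: Bu3SnH, Pd(PPh3)2Cl2 (cat.), THF, 0 °C → rt
Reagents that add atoms: tributyltin hydride (CCCC[SnH](CCCC)CCCC)
Why: Palladium-catalysed syn-hydrostannylation places tin on the terminal carbon because the propargylic carbon is fully substituted, which should give the (E)-vinylstannane.

**Lactate-derived ketone**

Step 10
Reactants: 17 ethyl (S)-lactate
Product: 18 (S)-2-hydroxy-N-methoxy-N-methylpropanamide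
Conditions: MeNH(OMe)·HCl, i-PrMgCl, THF, −20 → 0 °C
Reagents that add atoms: N,O-dimethylhydroxylamine hydrochloride (CNOC.Cl)
Why: Aminolysis of the ester by the magnesium amide gives the Weinreb amide without racemization of the lactate centre.

Step 11
Reactants: 18 Weinreb amide
Product: 19 (S)-2-hydroxypentan-3-one
Conditions: EtMgBr (3 equiv), THF, 0 °C → rt; aq. NH4Cl
Reagents that add atoms: ethylmagnesium bromide (CC[Mg]Br)
Why: Grignard addition to a Weinreb amide stops at the ketone because the magnesium chelate survives until work-up.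

Step 12
Reactants: 19 hydroxy ketone
Product: 20 (S)-3-oxopentan-2-yl benzoate
Conditions: Bz2O, DMAP (cat.), i-Pr2NEt, CH2Cl2, rt
Reagents that add atoms: benzoic anhydride (O=C(OC(=O)c1ccccc1)c1ccccc1)
Why: DMAP-catalysed acylation of the secondary alcohol gives the ethyl ketone used in the Paterson anti-aldol.

**Fragment B**

Step 13
Reactants: 21 geraniol
Product: 22 [(2S,3S)-3-methyl-3-(4-methylpent-3-en-1-yl)oxiran-2-yl]methanol
Conditions: Ti(OiPr)4 (5 mol%), L-(+)-diethyl tartrate (6 mol%), t-BuOOH, 4 Å MS, CH2Cl2, −20 °C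
Reagents that add atoms: tert-butyl hydroperoxide (CC(C)(C)OO)
Why: Sharpless asymmetric epoxidation delivers oxygen to one face of the allylic alcohol and sets the future tertiary carbinol centre as S; the remote alkene is not an allylic alcohol and does not react.

Step 14
Reactants: 22 epoxy alcohol
Product: 23 (2R,3S)-2-(chloromethyl)-3-methyl-3-(4-methylpent-3-en-1-yl)oxirane
Conditions: PPh3, CCl4, NaHCO3, reflux
Reagents that add atoms: tetrachloromethane (ClC(Cl)(Cl)Cl)
Why: Appel chlorination of the primary alcohol under buffered conditions leaves the epoxide intact.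

Step 15
Reactants: 23 epoxy chloride
Product: 25 (S)-4,8-dimethylnon-7-en-2-yn-4-ol, via dilithio alkynol 24 (not isolated)
Conditions: n-BuLi (3.2 equiv), THF, −78 → −20 °C; then MeI (1.1 equiv), DMPU, −20 °C → rt
Reagents that add atoms: iodomethane (CI)
Why: Base-induced fragmentation of the 2,3-epoxy chloride (deprotonation next to chlorine, epoxide opening, loss of HCl from the vinyl chloride) gives the tertiary propargylic alkoxide with retention at the carbinol carbon, and the acetylide formed by the third equivalent is C-methylated.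

Step 16
Reactants: 25 alkynol
Product: 26 (S)-triethyl[(4,8-dimethylnon-7-en-2-yn-4-yl)oxy]silane
Conditions: TESOTf, 2,6-lutidine, CH2Cl2, −78 → 0 °C
Reagents that add atoms: triethylsilyl trifluoromethanesulfonate (CC[Si](CC)(CC)OS(=O)(=O)C(F)(F)F)
Why: Silylation of the hindered tertiary alcohol with the silyl triflate prevents lactol formation with the aldehyde made in step 18.

Step 17
Reactants: 26 silyl ether
Product: 28 (S,E)-triethyl[(2-iodo-4,8-dimethylnona-2,7-dien-4-yl)oxy]silane, via alkenylzirconocene 27 (not isolated)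
Conditions: Cp2Zr(H)Cl (2.5 equiv), THF, 50 °C; then I2, 0 °C
Reagents that add atoms: iodine (II)
Why: Hydrozirconation with excess reagent adds Zr–H syn and equilibrates zirconium to the carbon next to methyl, away from the quaternary centre, and iodinolysis with retention should give the (E)-2-iodoalkene.

Step 18
Reactants: 28 iodo diene
Product: 30 (S,E)-6-iodo-4-methyl-4-(triethylsilyloxy)hept-5-enal, via vicinal diol 29 (not isolated)
Conditions: OsO4 (2 mol%), NaIO4 (4 equiv), 2,6-lutidine, dioxane/H2O (3:1), rt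
Reagents that add atoms: sodium periodate ([Na+].[O-]I(=O)(=O)=O), osmium tetroxide (O=[Os](=O)(=O)=O)
Why: Lemieux–Johnson cleavage: OsO4, regenerated by NaIO4, dihydroxylates the electron-rich trisubstituted alkene and periodate cleaves the diol, while the hindered, electron-poor iodoalkene should be spared.

Step 19
Reactants: 20 (S)-3-oxopentan-2-yl benzoate; 30 aldehyde
Product: 32 (2S,4R,5R,8S,E)-5-hydroxy-10-iodo-4,8-dimethyl-3-oxo-8-(triethylsilyloxy)undec-9-en-2-yl benzoate, via boron enolate 31 (not isolated)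
Conditions: c-Hex2BCl, Me2NEt, Et2O, −78 → 0 °C; then 30, −78 → −20 °C; H2O2, MeOH, pH 7 buffer
Reagents that add atoms: none
Why: Paterson anti-aldol: the (E)-enol borinate reacts through a chair transition state whose face is fixed by the benzoate-bearing centre, which should give the 4,5-anti adduct and set the methoxy-bearing carbon and its methyl-bearing neighbour.

Step 20
Reactants: 32 aldol adduct
Product: 33 (2S,4R,5R,8S,E)-10-iodo-5-methoxy-4,8-dimethyl-3-oxo-8-(triethylsilyloxy)undec-9-en-2-yl benzoate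
Conditions: Me3OBF4, 1,8-bis(dimethylamino)naphthalene, CH2Cl2, 0 °C → rt
Reagents that add atoms: trimethyloxonium tetrafluoroborate (C[O+](C)C.F[B-](F)(F)F)
Why: O-Methylation with Meerwein's salt and a non-nucleophilic base alkylates the β-hydroxy ketone without retro-aldol or elimination.

Step 21
Reactants: 33 methyl ether
Product: 34 (4R,5R,8S,E)-10-iodo-5-methoxy-4,8-dimethyl-8-(triethylsilyloxy)undec-9-en-3-one
Conditions: SmI2 (2.5 equiv), THF/MeOH, 0 °C
Reagents that add atoms: none
Why: SmI2 cleaves the α-acyloxy C–O bond by two single-electron transfers and gives the ethyl ketone; the iodoalkene should survive in the absence of HMPA.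

Step 22
Reactants: 34 ethyl ketone; 35 (R)-2,2-dimethyl-1,3-dioxolane-4-carbaldehyde
Product: 37 (1S,2R,4R,5R,8S,E)-1-[(R)-2,2-dimethyl-1,3-dioxolan-4-yl]-1-hydroxy-10-iodo-5-methoxy-2,4,8-trimethyl-8-(triethylsilyloxy)undec-9-en-3-one, via boron enolate 36 (not isolated)
Conditions: c-Hex2BCl, Et3N, Et2O, −78 → 0 °C; then 35, −78 → −20 °C; H2O2, MeOH, pH 7 buffer
Reagents that add atoms: none
Why: Paterson anti-aldol under substrate control: the (E)-enol borinate adds on the face opposite the α′-methyl group (anti,anti) while the α-alkoxy aldehyde reacts in the Felkin sense, a matched pair that should set both new centres.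

Step 23
Reactants: 37 β-hydroxy ketone
Product: 38 (1S,2S,3S,4S,5R,8S,E)-1-[(R)-2,2-dimethyl-1,3-dioxolan-4-yl]-10-iodo-5-methoxy-2,4,8-trimethyl-8-(triethylsilyloxy)undec-9-ene-1,3-diol
Conditions: Me4NBH(OAc)3, MeCN/AcOH (1:1), −30 → −20 °C
Reagents that add atoms: none
Why: Evans–Saksena reduction: the hydroxyl-bound acetoxyborohydride delivers hydride intramolecularly and should give the 1,3-anti diol.

Step 24
Reactants: 38 anti-1,3-diol
Product: 39 di-tert-butylsilylene acetal of diol 38 (all centres as in 38)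
Conditions: t-Bu2Si(OTf)2, 2,6-lutidine, CH2Cl2, 0 °C → rt
Reagents that add atoms: di-tert-butylsilyl bis(trifluoromethanesulfonate) (CC(C)(C)[Si](OS(=O)(=O)C(F)(F)F)(OS(=O)(=O)C(F)(F)F)C(C)(C)C)
Why: The silyl bis-triflate bridges the 1,3-diol as a six-membered silylene that later outlasts the conditions which free the neighbouring hydroxyl for furanone formation.

Step 25
Reactants: 39 silylene acetonide
Product: 40 terminal (R)-1,2-diol from 39 (acetonide removed, silylene and silyl ether kept)
Conditions: CuCl2·2H2O, MeCN, 0 °C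
Reagents that add atoms: none
Why: The terminal dioxolane is hydrolysed by the mild Lewis acid faster than the silylene or the tertiary silyl ether.

Step 26
Reactants: 40 diol
Product: 41 bis(triethylsilyl) ether of diol 40
Conditions: TESOTf, 2,6-lutidine, CH2Cl2, −78 → 0 °C
Reagents that add atoms: triethylsilyl trifluoromethanesulfonate (CC[Si](CC)(CC)OS(=O)(=O)C(F)(F)F)
Why: Standard silylation of the primary and the hindered secondary alcohol.

Step 27
Reactants: 41 bis-silyl ether
Product: 43 α-(triethylsilyloxy) aldehyde (primary position of 41 oxidized), via primary alcohol 42 (not isolated)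
Conditions: (COCl)2, DMSO, CH2Cl2, −78 → −40 °C; then Et3N, −78 °C → rt
Reagents that add atoms: none
Why: Under Swern conditions a primary triethylsilyl ether is cleaved and oxidized in situ while secondary and tertiary silyl ethers stay, so the aldehyde should form directly.

Step 28
Reactants: 43 aldehyde; 44 2,2,6-trimethyl-4H-1,3-dioxin-4-one
Product: 46 δ-hydroxy dioxinone (carbinol epimers), via lithium dienolate 45 (not isolated)
Conditions: LiN(i-Pr)2, THF, −78 °C (44); then 43, −78 °C; aq. NH4Cl
Reagents that add atoms: none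
Why: Vinylogous aldol addition of the γ-lithiated dioxinone at low temperature; the new carbinol centre is left uncontrolled because it is oxidized next.

Step 29
Reactants: 46 hydroxy dioxinone
Product: 47 β-keto dioxinone (fragment B)
Conditions: Dess–Martin periodinane, NaHCO3, CH2Cl2, 0 °C → rt
Reagents that add atoms: none
Why: Buffered Dess–Martin oxidation gives the ketone, which enolizes toward the dioxinone side and so should not epimerize the α-silyloxy centre.

**Endgame**

Step 30
Reactants: 47 keto dioxinone; 16 hydroxy lactone vinylstannane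
Product: 48 β,δ-diketo ester joining fragments A and B
Conditions: toluene (0.1 M), 105 °C
Reagents that add atoms: none
Why: Retro-[4+2] loss of acetone gives an acylketene that is captured by the secondary alcohol under neutral conditions, which spares the β-acyloxy lactone from base.

Step 31
Reactants: 48 diketo ester
Product: 50 3(2H)-furanone seco compound, via hydroxy diketone 49 (not isolated)
Conditions: PPTS (0.3 equiv), MeOH/CH2Cl2 (1:1), 0 °C → rt
Reagents that add atoms: none
Why: Mild acid removes the secondary silyl ether next to the ketone, the freed hydroxyl closes the five-membered hemiketal on the central ketone (5-exo-trig) and water is lost to the vinylogous ester; the silylene-protected neighbour cannot compete to give a pyranone.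

Step 32
Reactants: 50 furanone seco compound
Product: 51 protected macrolide (silylene and tertiary triethylsilyl ether in place)
Conditions: Pd2(dba)3·CHCl3 (0.2 equiv), AsPh3 (0.8 equiv), DMF/THF (1:1), 1 mM, rt → 40 °C
Reagents that add atoms: none
Why: Stille macrocyclization at high dilution joins the (E)-vinylstannane and the (E)-iodoalkene with retention of both geometries, under base-free conditions that should not epimerize the furanone carbon.

Step 33
Reactants: 51 protected macrolide
Product: 52 CNP0226414.1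
Conditions: HF·pyridine, pyridine, THF, 0 °C → rt
Reagents that add atoms: none
Why: Pyridine-buffered HF cleaves the silylene and the tertiary silyl ether without base, which would eliminate the β-acyloxy lactone or epimerize the furanone carbon.

**Compound list**

1 | (S)-2-hydroxybutanoic acid | CC[C@H](O)C(=O)O | starting material
2 | pivalaldehyde | CC(C)(C)C=O | starting material
3 | (2S,5S)-2-tert-butyl-5-ethyl-1,3-dioxolan-4-one | CC[C@@H]1O[C@H](C(C)(C)C)OC1=O | intermediate
4 | 1-bromobut-2-yne | CC#CCBr | starting material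
5 | lithium (S)-2-tert-butyl-5-ethyl-1,3-dioxol-4-olate | CCC1=C(O[Li])O[C@@H](C(C)(C)C)O1 | intermediate
6 | (2S,5R)-5-(but-2-yn-1-yl)-2-tert-butyl-5-ethyl-1,3-dioxolan-4-one | CC[C@]1(CC#CC)O[C@H](C(C)(C)C)OC1=O | intermediate
7 | (2S,5R)-5-[(Z)-but-2-en-1-yl]-2-tert-butyl-5-ethyl-1,3-dioxolan-4-one | CC[C@]1(C/C=C\C)O[C@H](C(C)(C)C)OC1=O | intermediate
8 | (R,Z)-2-ethylhex-4-ene-1,2-diol | CC[C@](C/C=C\C)(O)CO | intermediate
9 | (R,Z)-2-ethyl-2-hydroxyhex-4-enal | CC[C@](C/C=C\C)(O)C=O | intermediate
10 | (R,Z)-3-ethylhept-5-en-1-yn-3-ol | CC[C@](C/C=C\C)(O)C#C | intermediate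
11 | trimethyl orthoformate | COC(OC)OC | starting material
12 | (R,Z)-3-(dimethoxymethoxy)-3-ethylhept-5-en-1-yne | CC[C@](C/C=C\C)(OC(OC)OC)C#C | intermediate
13 | (3S,4S,6R)-6-ethyl-6-ethynyl-2-methoxy-3-methyltetrahydro-2H-pyran-4-yl trifluoroacetate (anomers) | FC(F)(F)C(=O)O[C@@H](C1)[C@H](C)C(OC)O[C@@]1(CC)C#C | intermediate
14 | (3S,4S,6R)-6-ethyl-6-ethynyl-2-methoxy-3-methyltetrahydro-2H-pyran-4-ol (anomers) | O[C@@H](C1)[C@H](C)C(OC)O[C@@]1(CC)C#C | intermediate
15 | (3S,4S,6R)-6-ethyl-6-ethynyl-4-hydroxy-3-methyltetrahydro-2H-pyran-2-one | O[C@@H](C1)[C@H](C)C(=O)O[C@@]1(CC)C#C | intermediate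
16 | (3S,4S,6R)-6-ethyl-4-hydroxy-3-methyl-6-[(E)-2-(tributylstannyl)vinyl]tetrahydro-2H-pyran-2-one | O[C@@H](C1)[C@H](C)C(=O)O[C@@]1(CC)/C=C/[Sn](CCCC)(CCCC)CCCC | intermediate
17 | ethyl (S)-lactate | CCOC(=O)[C@H](C)O | starting material
18 | (S)-2-hydroxy-N-methoxy-N-methylpropanamide | CON(C)C(=O)[C@H](C)O | intermediate
19 | (S)-2-hydroxypentan-3-one | CCC(=O)[C@H](C)O | intermediate
20 | (S)-3-oxopentan-2-yl benzoate | CCC(=O)[C@H](C)OC(=O)c1ccccc1 | intermediate
21 | geraniol | CC(C)=CCC/C(C)=C/CO | starting material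
22 | [(2S,3S)-3-methyl-3-(4-methylpent-3-en-1-yl)oxiran-2-yl]methanol | OC[C@H]1[C@](C)(CCC=C(C)C)O1 | intermediate
23 | (2R,3S)-2-(chloromethyl)-3-methyl-3-(4-methylpent-3-en-1-yl)oxirane | ClC[C@H]1[C@](C)(CCC=C(C)C)O1 | intermediate
24 | dilithium salt of (S)-3,7-dimethyloct-6-en-1-yn-3-ol | [Li]C#C[C@@](C)(O[Li])CCC=C(C)C | intermediate
25 | (S)-4,8-dimethylnon-7-en-2-yn-4-ol | CC#C[C@@](C)(O)CCC=C(C)C | intermediate
26 | (S)-triethyl[(4,8-dimethylnon-7-en-2-yn-4-yl)oxy]silane | CC#C[C@@](C)(O[Si](CC)(CC)CC)CCC=C(C)C | intermediate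
27 | chloro[(S,E)-4,8-dimethyl-4-(triethylsilyloxy)nona-2,7-dien-2-yl]zirconocene | C/C(=C\[C@@](C)(O[Si](CC)(CC)CC)CCC=C(C)C)[Zr](Cl)(C1C=CC=C1)C1C=CC=C1 | intermediate
28 | (S,E)-triethyl[(2-iodo-4,8-dimethylnona-2,7-dien-4-yl)oxy]silane | I/C(C)=C/[C@@](C)(O[Si](CC)(CC)CC)CCC=C(C)C | intermediate
29 | (6S,E)-8-iodo-2,6-dimethyl-6-(triethylsilyloxy)non-7-ene-2,3-diol (C3 epimers) | I/C(C)=C/[C@@](C)(O[Si](CC)(CC)CC)CCC(O)C(C)(C)O | intermediate
30 | (S,E)-6-iodo-4-methyl-4-(triethylsilyloxy)hept-5-enal | I/C(C)=C/[C@@](C)(O[Si](CC)(CC)CC)CCC=O | intermediate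
31 | (E)-dicyclohexylboron enolate of 20 | C/C=C(/OB(C1CCCCC1)C1CCCCC1)[C@H](C)OC(=O)c1ccccc1 | intermediate
32 | (2S,4R,5R,8S,E)-5-hydroxy-10-iodo-4,8-dimethyl-3-oxo-8-(triethylsilyloxy)undec-9-en-2-yl benzoate | I/C(C)=C/[C@@](C)(O[Si](CC)(CC)CC)CC[C@@H](O)[C@@H](C)C(=O)[C@H](C)OC(=O)c1ccccc1 | intermediate
33 | (2S,4R,5R,8S,E)-10-iodo-5-methoxy-4,8-dimethyl-3-oxo-8-(triethylsilyloxy)undec-9-en-2-yl benzoate | I/C(C)=C/[C@@](C)(O[Si](CC)(CC)CC)CC[C@@H](OC)[C@@H](C)C(=O)[C@H](C)OC(=O)c1ccccc1 | intermediate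
34 | (4R,5R,8S,E)-10-iodo-5-methoxy-4,8-dimethyl-8-(triethylsilyloxy)undec-9-en-3-one | I/C(C)=C/[C@@](C)(O[Si](CC)(CC)CC)CC[C@@H](OC)[C@@H](C)C(=O)CC | intermediate
35 | (R)-2,2-dimethyl-1,3-dioxolane-4-carbaldehyde | O=C[C@H]1COC(C)(C)O1 | starting material
36 | (E)-dicyclohexylboron enolate of 34 | I/C(C)=C/[C@@](C)(O[Si](CC)(CC)CC)CC[C@@H](OC)[C@@H](C)C(\OB(C1CCCCC1)C1CCCCC1)=C/C | intermediate
37 | (1S,2R,4R,5R,8S,E)-1-[(R)-2,2-dimethyl-1,3-dioxolan-4-yl]-1-hydroxy-10-iodo-5-methoxy-2,4,8-trimethyl-8-(triethylsilyloxy)undec-9-en-3-one | I/C(C)=C/[C@@](C)(O[Si](CC)(CC)CC)CC[C@@H](OC)[C@@H](C)C(=O)[C@H](C)[C@H](O)[C@H]1COC(C)(C)O1 | intermediate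
38 | (1S,2S,3S,4S,5R,8S,E)-1-[(R)-2,2-dimethyl-1,3-dioxolan-4-yl]-10-iodo-5-methoxy-2,4,8-trimethyl-8-(triethylsilyloxy)undec-9-ene-1,3-diol | I/C(C)=C/[C@@](C)(O[Si](CC)(CC)CC)CC[C@@H](OC)[C@@H](C)[C@@H](O)[C@H](C)[C@H](O)[C@H]1COC(C)(C)O1 | intermediate
39 | di-tert-butylsilylene acetal of diol 38 | I/C(C)=C/[C@@](C)(O[Si](CC)(CC)CC)CC[C@@H](OC)[C@@H](C)[C@H]2O[Si](C(C)(C)C)(C(C)(C)C)O[C@@H]([C@H]2C)[C@H]1COC(C)(C)O1 | intermediate
40 | terminal (R)-1,2-diol from 39 | I/C(C)=C/[C@@](C)(O[Si](CC)(CC)CC)CC[C@@H](OC)[C@@H](C)[C@H]2O[Si](C(C)(C)C)(C(C)(C)C)O[C@@H]([C@H]2C)[C@H](O)CO | intermediate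
41 | bis(triethylsilyl) ether of 40 | I/C(C)=C/[C@@](C)(O[Si](CC)(CC)CC)CC[C@@H](OC)[C@@H](C)[C@H]2O[Si](C(C)(C)C)(C(C)(C)C)O[C@@H]([C@H]2C)[C@H](O[Si](CC)(CC)CC)CO[Si](CC)(CC)CC | intermediate
42 | primary alcohol from 41 (secondary silyl ether kept) | I/C(C)=C/[C@@](C)(O[Si](CC)(CC)CC)CC[C@@H](OC)[C@@H](C)[C@H]2O[Si](C(C)(C)C)(C(C)(C)C)O[C@@H]([C@H]2C)[C@H](O[Si](CC)(CC)CC)CO | intermediate
43 | α-(triethylsilyloxy) aldehyde | I/C(C)=C/[C@@](C)(O[Si](CC)(CC)CC)CC[C@@H](OC)[C@@H](C)[C@H]2O[Si](C(C)(C)C)(C(C)(C)C)O[C@@H]([C@H]2C)[C@H](O[Si](CC)(CC)CC)C=O | intermediate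
44 | 2,2,6-trimethyl-4H-1,3-dioxin-4-one | CC1=CC(=O)OC(C)(C)O1 | starting material
45 | lithium dienolate of 44 | C=C1C=C(O[Li])OC(C)(C)O1 | intermediate
46 | δ-hydroxy dioxinone (carbinol epimers) | I/C(C)=C/[C@@](C)(O[Si](CC)(CC)CC)CC[C@@H](OC)[C@@H](C)[C@H]2O[Si](C(C)(C)C)(C(C)(C)C)O[C@@H]([C@H]2C)[C@H](O[Si](CC)(CC)CC)C(O)CC1=CC(=O)OC(C)(C)O1 | intermediate
47 | β-keto dioxinone (fragment B) | I/C(C)=C/[C@@](C)(O[Si](CC)(CC)CC)CC[C@@H](OC)[C@@H](C)[C@H]2O[Si](C(C)(C)C)(C(C)(C)C)O[C@@H]([C@H]2C)[C@H](O[Si](CC)(CC)CC)C(=O)CC1=CC(=O)OC(C)(C)O1 | intermediate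
48 | β,δ-diketo ester of 16 | I/C(C)=C/[C@@](C)(O[Si](CC)(CC)CC)CC[C@@H](OC)[C@@H](C)[C@H]2O[Si](C(C)(C)C)(C(C)(C)C)O[C@@H]([C@H]2C)[C@H](O[Si](CC)(CC)CC)C(=O)CC(=O)CC(=O)O[C@@H](C1)[C@H](C)C(=O)O[C@@]1(CC)/C=C/[Sn](CCCC)(CCCC)CCCC | intermediate
49 | α′-hydroxy β,δ-diketo ester | I/C(C)=C/[C@@](C)(O[Si](CC)(CC)CC)CC[C@@H](OC)[C@@H](C)[C@H]2O[Si](C(C)(C)C)(C(C)(C)C)O[C@@H]([C@H]2C)[C@H](O)C(=O)CC(=O)CC(=O)O[C@@H](C1)[C@H](C)C(=O)O[C@@]1(CC)/C=C/[Sn](CCCC)(CCCC)CCCC | intermediate
50 | 3(2H)-furanone seco compound | I/C(C)=C/[C@@](C)(O[Si](CC)(CC)CC)CC[C@@H](OC)[C@@H](C)[C@H]2O[Si](C(C)(C)C)(C(C)(C)C)O[C@@H]([C@H]2C)[C@@H]3OC(=CC3=O)CC(=O)O[C@@H](C1)[C@H](C)C(=O)O[C@@]1(CC)/C=C/[Sn](CCCC)(CCCC)CCCC | intermediate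
51 | protected macrolide | CC[C@]12/C=C/C(C)=C/[C@@](C)(O[Si](CC)(CC)CC)CC[C@@H](OC)[C@@H](C)[C@H]3O[Si](C(C)(C)C)(C(C)(C)C)O[C@@H]([C@H]3C)[C@@H]4OC(=CC4=O)CC(=O)O[C@@H](C1)[C@H](C)C(=O)O2 | intermediate
52 | CNP0226414.1 | CC[C@]12/C=C/C(C)=C/[C@@](C)(O)CC[C@@H](OC)[C@@H](C)[C@@H](O)[C@H](C)[C@H](O)[C@@H]3OC(=CC3=O)CC(=O)O[C@@H](C1)[C@H](C)C(=O)O2 | target

**Totals and risks**

Total step count: 33
Longest linear sequence: 21 steps (geraniol 21 to 52, steps 13–33)

Steps most likely to fail:

1. Step 7. The orthoformate-derived cation may be too weak an electrophile for the 1,2-disubstituted alkene, so that ionization of the tertiary propargylic C–O bond or loss of the one-carbon unit wins, or chair selection at the quaternary carbon may be low. The fallback uses known chemistry, closes the ring at O1–C2 and makes the C3–C4 bond by crotylboration; it sets out from 10 and comes back at 14. Silylation of 10 (TESOTf, 2,6-lutidine) gives (R,Z)-triethyl[(3-ethylhept-5-en-1-yn-3-yl)oxy]silane F1. Ozonolysis of the (Z)-alkene (O3, CH2Cl2/MeOH, −78 °C; Me2S), which is faster than attack on the alkyne, gives (R)-3-ethyl-3-(triethylsilyloxy)pent-4-ynal F2. Brown crotylboration with the (E)-crotyldiisopinocampheylborane antipode that delivers the (3R,4S) anti adduct gives (3R,4S,6R)-6-ethyl-3-methyl-6-(triethylsilyloxy)oct-1-en-7-yn-4-ol F3. Ozonolysis of the vinyl group gives (2S,3S,5R)-5-ethyl-3-hydroxy-2-methyl-5-(triethylsilyloxy)hept-6-ynal F4. Camphorsulfonic acid in methanol removes the silyl group, closes the lactol and forms the methyl acetal 14.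

2. Step 30. Intramolecular O-acylation of the acylketene by the enolized ketone (closure to a 4-hydroxy-2-pyranone) may outrun capture by the hindered secondary alcohol. The fallback sets out from 47 and comes back at 50. 47 is heated in toluene with a large excess of methanol (sealed tube, 100 °C), so that an unhindered alcohol in high concentration intercepts the acylketene and gives the methyl β,δ-diketo ester F5. PPTS in methanol as in step 31 gives the furanone methyl ester F6. Me3SnOH (1,2-dichloroethane, 70 °C) gives the furanone acetic acid F7. Yamaguchi esterification (2,4,6-trichlorobenzoyl chloride, Et3N; then 16, DMAP, toluene, rt) with the hydroxyl of 16 gives 50.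

3. Step 33. Ionization of the tertiary dienyl C–O bonds, or epimerization next to the furanone carbonyl, may occur during the fluoride exposure needed to cleave the silylene. The fallback sets out from 50 and comes back at 52. The silylene and the tertiary silyl ether are removed from 50 with HF·pyridine/pyridine before the diene exists, giving the triol vinylstannane F8. The Stille macrocyclization of step 32 is then run on the unprotected compound and gives 52 directly, so that the finished dienyl carbinol never meets fluoride.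

Further compounds
F1 | step 7 | (R,Z)-triethyl[(3-ethylhept-5-en-1-yn-3-yl)oxy]silane | CC[C@](C/C=C\C)(O[Si](CC)(CC)CC)C#C
F2 | step 7 | (R)-3-ethyl-3-(triethylsilyloxy)pent-4-ynal | CC[C@](CC=O)(O[Si](CC)(CC)CC)C#C
F3 | step 7 | (3R,4S,6R)-6-ethyl-3-methyl-6-(triethylsilyloxy)oct-1-en-7-yn-4-ol | O[C@@H](C[C@@](CC)(O[Si](CC)(CC)CC)C#C)[C@H](C)C=C
F4 | step 7 | (2S,3S,5R)-5-ethyl-3-hydroxy-2-methyl-5-(triethylsilyloxy)hept-6-ynal | O[C@@H](C[C@@](CC)(O[Si](CC)(CC)CC)C#C)[C@H](C)C=O
F5 | step 30 | methyl β,δ-diketo ester (methyl ester corresponding to 48) | I/C(C)=C/[C@@](C)(O[Si](CC)(CC)CC)CC[C@@H](OC)[C@@H](C)[C@H]2O[Si](C(C)(C)C)(C(C)(C)C)O[C@@H]([C@H]2C)[C@H](O[Si](CC)(CC)CC)C(=O)CC(=O)CC(=O)OC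
F6 | step 30 | furanone methyl ester | I/C(C)=C/[C@@](C)(O[Si](CC)(CC)CC)CC[C@@H](OC)[C@@H](C)[C@H]2O[Si](C(C)(C)C)(C(C)(C)C)O[C@@H]([C@H]2C)[C@@H]3OC(=CC3=O)CC(=O)OC
F7 | step 30 | furanone acetic acid | I/C(C)=C/[C@@](C)(O[Si](CC)(CC)CC)CC[C@@H](OC)[C@@H](C)[C@H]2O[Si](C(C)(C)C)(C(C)(C)C)O[C@@H]([C@H]2C)[C@@H]3OC(=CC3=O)CC(=O)O
F8 | step 33 | triol vinylstannane (50 without silylene and triethylsilyl groups) | I/C(C)=C/[C@@](C)(O)CC[C@@H](OC)[C@@H](C)[C@@H](O)[C@H](C)[C@H](O)[C@@H]3OC(=CC3=O)CC(=O)O[C@@H](C1)[C@H](C)C(=O)O[C@@]1(CC)/C=C/[Sn](CCCC)(CCCC)CCCC
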